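**Retrosynthetic overview**

1. Locants of 1H-isochromene are used throughout (O2, C1, C3, C4, C4a, C5, C6, C7, C8, C8a). The pyran ring is opened last at O2–C3, which leads back to an enynone with a free C1 hydroxymethyl group and a C3≡C4 alkyne (6-endo-dig hydroalkoxylation in the forward sense).
2. The carbocycle C4a–C5–C6–C7–C8–C8a is cut at C5–C6 and at C4a=C8a. In the forward sense this is a one-pot Mukaiyama aldol / intramolecular Horner–Wadsworth–Emmons union of an aldehyde–ketophosphonate (C6, C7, C8, C8a, C1) with the enol silane of an alkynyl methyl ketone (C5, C4a, C4≡C3, propenyl).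
3. Enabling feature: in the cyclohexenone ring the C6 carbinol is beta to C4a, and C4a=C8a is the alpha,beta-bond of the C8 ketone. C8 sits between the fully substituted C7 and C8a, so a phosphonate at C8a gives one defined carbanion, C7 cannot epimerise and steers C6, and the ynone can enolise only at C5.
4. C7 comes from methyl (R)-2-methylglycidate. The hindered tertiary aryl ester is made early, on the open-chain hydroxy ester, by acylium-type acylation; the phenol travels as a silyl ether.
5. Order of ring formation: carbocycle (step 14), then pyran (step 16).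

Key step: step 14

Remark: methyl (R)-2-methylglycidate, diethyl (2-hydroxyethyl)phosphonate and (E)-1-bromoprop-1-ene are taken as catalogue chemicals.

**Route**

Step 1
Reactants: 1 orsellinic acid (2,4-dihydroxy-6-methylbenzoic acid)
Product: 2 benzyl 2,4-dihydroxy-6-methylbenzoate
Conditions: BnBr, KHCO3, DMF, rt
Reagents that add atoms: benzyl bromide BrCc1ccccc1
Why: Carboxylate O-alkylation (SN2); the hydrogen carbonate deprotonates only the carboxylic acid, so both phenols should stay free, and the benzyl ester can later be removed by hydrogenolysis without touching a silyl ether.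

Step 2
Reactants: 2 benzyl 2,4-dihydroxy-6-methylbenzoate
Product: 3 benzyl 2-hydroxy-6-methyl-4-(triisopropylsilyloxy)benzoate
Conditions: i-Pr3SiCl, imidazole, CH2Cl2, 0 °C to rt
Reagents that add atoms: chlorotriisopropylsilane CC(C)[Si](Cl)(C(C)C)C(C)C
Why: Silyl ether formation at the free para-hydroxyl; the ortho-hydroxyl is hydrogen-bonded to the ester carbonyl and flanked by it, so monosilylation should be regioselective.

Step 3
Reactants: 3 benzyl 2-hydroxy-6-methyl-4-(triisopropylsilyloxy)benzoate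
Product: 4 benzyl 2-methoxy-6-methyl-4-(triisopropylsilyloxy)benzoate
Conditions: MeI, K2CO3, acetone, 50 °C
Reagents that add atoms: iodomethane CI
Why: Williamson O-methylation of the remaining chelated phenol under anhydrous conditions that the aryl triisopropylsilyl ether and the benzyl ester should tolerate.

Step 4
Reactants: 4 benzyl 2-methoxy-6-methyl-4-(triisopropylsilyloxy)benzoate
Product: 5 2-methoxy-6-methyl-4-(triisopropylsilyloxy)benzoic acid
Conditions: H2 (1 atm), Pd/C, EtOAc, rt
Reagents that add atoms: none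
Why: Hydrogenolysis of the benzyl ester should free the hindered acid without the basic hydrolysis that would cleave the aryl silyl ether.

Step 5
Reactants: 6 methyl (2R)-2-methyloxirane-2-carboxylate (methyl (R)-2-methylglycidate)
Product: 7 methyl (2R)-3-(benzyloxy)-2-hydroxy-2-methylpropanoate
Conditions: BnOH, BF3·OEt2 (cat.), CH2Cl2, 0 °C to rt
Reagents that add atoms: benzyl alcohol OCc1ccccc1
Why: Lewis-acid-catalysed epoxide opening (SN2) at the unsubstituted CH2, the carbon next to the ester being deactivated towards ionisation; the quaternary stereocentre is not touched and keeps its (R) configuration.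

Step 6
Reactants: 5 2-methoxy-6-methyl-4-(triisopropylsilyloxy)benzoic acid; 7 methyl (2R)-3-(benzyloxy)-2-hydroxy-2-methylpropanoate
Product: 9 methyl (2R)-3-(benzyloxy)-2-{[2-methoxy-6-methyl-4-(triisopropylsilyloxy)benzoyl]oxy}-2-methylpropanoate, via mixed trifluoroacetic anhydride 8 (not isolated)
Conditions: 5, (CF3CO)2O, CH2Cl2, 0 °C; then 7, 0 °C to rt
Reagents that add atoms: none
Why: Esterification of a hindered acid through its mixed trifluoroacetic anhydride: the 2,6-disubstituted, electron-rich aroyl group of 8 should ionise to a linear acylium ion that escapes the ortho blockade and can acylate even a tertiary alcohol, the C–O bond at the stereocentre staying intact.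

Step 7
Reactants: 10 diethyl (2-hydroxyethyl)phosphonate
Product: 11 diethyl [2-(tert-butyldimethylsilyloxy)ethyl]phosphonate
Conditions: t-BuMe2SiCl, imidazole, CH2Cl2, rt
Reagents that add atoms: tert-butylchlorodimethylsilane CC(C)(C)[Si](C)(C)Cl
Why: Standard silyl ether formation at a primary alcohol.

Step 8
Reactants: 11 diethyl [2-(tert-butyldimethylsilyloxy)ethyl]phosphonate; 9 methyl (2R)-3-(benzyloxy)-2-{[2-methoxy-6-methyl-4-(triisopropylsilyloxy)benzoyl]oxy}-2-methylpropanoate
Product: 13 diethyl [(4R)-5-(benzyloxy)-1-(tert-butyldimethylsilyloxy)-4-{[2-methoxy-6-methyl-4-(triisopropylsilyloxy)benzoyl]oxy}-4-methyl-3-oxopentan-2-yl]phosphonate as a mixture of epimers at the phosphonate carbon, via alpha-lithio phosphonate 12 (not isolated)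
Conditions: 11 (2.3 equiv), n-BuLi (2.2 equiv), THF, −78 °C; then 9, −78 to −40 °C; aq. NH4Cl
Reagents that add atoms: none
Why: Claisen-type acylation of the alpha-lithio phosphonate by the methyl ester (beta-ketophosphonate synthesis); the second equivalent deprotonates the product and so protects it from further addition, the shielded 2,6-disubstituted aryl ester should not be attacked, and the new centre at the phosphonate carbon forms as a mixture of epimers that does not matter.

Step 9
Reactants: 13 diethyl [(4R)-5-(benzyloxy)-1-(tert-butyldimethylsilyloxy)-4-{[2-methoxy-6-methyl-4-(triisopropylsilyloxy)benzoyl]oxy}-4-methyl-3-oxopentan-2-yl]phosphonate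
Product: 14 diethyl [(4R)-1-(tert-butyldimethylsilyloxy)-5-hydroxy-4-{[2-methoxy-6-methyl-4-(triisopropylsilyloxy)benzoyl]oxy}-4-methyl-3-oxopentan-2-yl]phosphonate
Conditions: H2 (1 atm), Pd/C, EtOAc, rt
Reagents that add atoms: none
Why: Hydrogenolysis of the alkyl benzyl ether in a non-protic solvent should leave both silyl ethers, the ketone, the phosphonate and the aryl ester untouched.

Step 10
Reactants: 14 diethyl [(4R)-1-(tert-butyldimethylsilyloxy)-5-hydroxy-4-{[2-methoxy-6-methyl-4-(triisopropylsilyloxy)benzoyl]oxy}-4-methyl-3-oxopentan-2-yl]phosphonate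
Product: 15 diethyl [(4R)-1-(tert-butyldimethylsilyloxy)-4-{[2-methoxy-6-methyl-4-(triisopropylsilyloxy)benzoyl]oxy}-4-methyl-3,5-dioxopentan-2-yl]phosphonate
Conditions: Dess–Martin periodinane, CH2Cl2, 0 °C to rt; used crude
Reagents that add atoms: none
Why: Dess–Martin oxidation of the neopentyl-type primary alcohol to the aldehyde under neutral conditions; the adjacent centre bears no hydrogen and cannot epimerise, and the sensitive beta-keto aldehyde is used directly.

Step 11
Reactants: 16 but-3-yn-2-ol (racemic); 17 (E)-1-bromoprop-1-ene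
Product: 18 (5E)-hept-5-en-3-yn-2-ol (racemic)
Conditions: Pd(PPh3)2Cl2 (cat.), CuI (cat.), Et3N, THF, rt
Reagents that add atoms: none
Why: Sonogashira coupling of the terminal alkyne with the alkenyl bromide, which proceeds with retention of the (E) geometry.

Step 12
Reactants: 18 (5E)-hept-5-en-3-yn-2-ol
Product: 19 (5E)-hept-5-en-3-yn-2-one
Conditions: MnO2, CH2Cl2, rt
Reagents that add atoms: none
Why: MnO2 oxidises the activated propargylic alcohol to the ynone and removes the irrelevant carbinol stereocentre.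

Step 13
Reactants: 19 (5E)-hept-5-en-3-yn-2-one
Product: 20 (5E)-2-(trimethylsilyloxy)hepta-1,5-dien-3-yne
Conditions: Me3SiOTf, Et3N, Et2O, 0 °C
Reagents that add atoms: trimethylsilyl trifluoromethanesulfonate C[Si](C)(C)OS(=O)(=O)C(F)(F)F
Why: Soft enolisation and O-silylation (enol silane formation); only the methyl group of 19 bears alpha-hydrogens, so a single enol silane can form.

Step 14
Reactants: 15 diethyl [(4R)-1-(tert-butyldimethylsilyloxy)-4-{[2-methoxy-6-methyl-4-(triisopropylsilyloxy)benzoyl]oxy}-4-methyl-3,5-dioxopentan-2-yl]phosphonate; 20 (5E)-2-(trimethylsilyloxy)hepta-1,5-dien-3-yne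
Product: 22 (1R,6R)-3-[(tert-butyldimethylsilyloxy)methyl]-6-hydroxy-1-methyl-2-oxo-4-[(3E)-pent-3-en-1-yn-1-yl]cyclohex-3-en-1-yl 2-methoxy-6-methyl-4-(triisopropylsilyloxy)benzoate, via difluoroboron aldolate 21 (not isolated)
Conditions: 20 (1.5 equiv), BF3·OEt2 (2.5 equiv), CH2Cl2, −78 °C; then i-Pr2NEt, LiCl, MeCN, −40 to 40 °C; aq. NaHCO3
Reagents that add atoms: none
Why: BF3 activates the aldehyde of 15 and the terminal carbon of enol silane 20 adds through an open transition state (Mukaiyama aldol, Me3SiF lost) to make the C5–C6 bond and boron aldolate 21; LiCl/i-Pr2NEt then removes the proton on the phosphonate carbon, whose carbanion adds to the boron-chelated alkynyl ketone and expels diethyl phosphate (intramolecular Horner–Wadsworth–Emmons), making the C4a=C8a bond. The closest known reaction types are BF3-mediated Mukaiyama aldol additions of alkynyl ketone enol silanes to alpha-oxygenated aldehydes and LiCl/amine-promoted intramolecular Horner–Wadsworth–Emmons cyclisations of beta-ketophosphonates onto ketones to give cyclohexenones. The carbocycle closes by 6-exo-trig addition of the C8a carbanion to the C4a carbonyl and the ring fixes the geometry of the tetrasubstituted alkene; the pyran ring is not closed here. The new stereocentre C6 is controlled by the fully substituted C7 next to the aldehyde: in the polar Felkin–Anh (Cornforth) arrangement the nucleophile comes in anti to the C7–O bond and past the methyl group rather than the acyl branch, which should give the (6R) carbinol with O6 cis to O7, while the stereocentre at C8a of 15 is destroyed. The step needs chemoselectivity and the substrate provides it: the enol silane finds a single aldehyde (the C8 ketone is shielded by C7), the phosphonate carbon is by far the most acidic position so a mild amine base suffices, C7 carries no hydrogen, and the C6 oxygen stays boron-bound so that it should neither add to the ynone, nor take over the aroyl group, nor start a retro-aldol cleavage.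

Step 15
Reactants: 22 (1R,6R)-3-[(tert-butyldimethylsilyloxy)methyl]-6-hydroxy-1-methyl-2-oxo-4-[(3E)-pent-3-en-1-yn-1-yl]cyclohex-3-en-1-yl 2-methoxy-6-methyl-4-(triisopropylsilyloxy)benzoate
Product: 23 (1R,6R)-6-hydroxy-3-(hydroxymethyl)-1-methyl-2-oxo-4-[(3E)-pent-3-en-1-yn-1-yl]cyclohex-3-en-1-yl 4-hydroxy-2-methoxy-6-methylbenzoate
Conditions: Bu4NF, AcOH (1:1), THF, 0 °C to rt
Reagents that add atoms: none
Why: Fluoride-induced cleavage of the aryl triisopropylsilyl and primary tert-butyldimethylsilyl ethers; the acetic acid buffer keeps alkoxides away, so the beta-hydroxy ketone should not undergo retro-aldol cleavage and the hindered ester should not migrate to the C6 hydroxyl.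

Step 16
Reactants: 23 (1R,6R)-6-hydroxy-3-(hydroxymethyl)-1-methyl-2-oxo-4-[(3E)-pent-3-en-1-yn-1-yl]cyclohex-3-en-1-yl 4-hydroxy-2-methoxy-6-methylbenzoate
Product: 24 (6R,7R)-6-hydroxy-7-methyl-8-oxo-3-[(1E)-prop-1-en-1-yl]-5,6,7,8-tetrahydro-1H-isochromen-7-yl 4-hydroxy-2-methoxy-6-methylbenzoate (CNP0187389.2)
Conditions: AgOTf (10 mol %), CH2Cl2, 0 °C to rt, dark
Reagents that add atoms: none
Why: Silver-catalysed 6-endo-dig hydroalkoxylation (cycloisomerisation): the C1 hydroxyl, held cis to the alkyne on the ring alkene, should add to the alkyne carbon that carries the propenyl group (the terminus of the enone-conjugated system and the position best able to bear positive charge), and protodemetalation gives the 2H-pyran without touching C6 or C7.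

**Compound list**

1 | orsellinic acid (2,4-dihydroxy-6-methylbenzoic acid) | Cc1cc(O)cc(O)c1C(=O)O | starting material
2 | benzyl 2,4-dihydroxy-6-methylbenzoate | Cc1cc(O)cc(O)c1C(=O)OCc1ccccc1 | intermediate
3 | benzyl 2-hydroxy-6-methyl-4-(triisopropylsilyloxy)benzoate | Cc1cc(O[Si](C(C)C)(C(C)C)C(C)C)cc(O)c1C(=O)OCc1ccccc1 | intermediate
4 | benzyl 2-methoxy-6-methyl-4-(triisopropylsilyloxy)benzoate | COc1cc(O[Si](C(C)C)(C(C)C)C(C)C)cc(C)c1C(=O)OCc1ccccc1 | intermediate
5 | 2-methoxy-6-methyl-4-(triisopropylsilyloxy)benzoic acid | COc1cc(O[Si](C(C)C)(C(C)C)C(C)C)cc(C)c1C(=O)O | intermediate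
6 | methyl (2R)-2-methyloxirane-2-carboxylate | COC(=O)[C@]1(C)OC1 | starting material
7 | methyl (2R)-3-(benzyloxy)-2-hydroxy-2-methylpropanoate | COC(=O)[C@](C)(O)COCc1ccccc1 | intermediate
8 | 2-methoxy-6-methyl-4-(triisopropylsilyloxy)benzoic trifluoroacetic anhydride | COc1cc(O[Si](C(C)C)(C(C)C)C(C)C)cc(C)c1C(=O)OC(=O)C(F)(F)F | intermediate (not isolated)
9 | methyl (2R)-3-(benzyloxy)-2-{[2-methoxy-6-methyl-4-(triisopropylsilyloxy)benzoyl]oxy}-2-methylpropanoate | COC(=O)[C@](C)(OC(=O)c1c(C)cc(O[Si](C(C)C)(C(C)C)C(C)C)cc1OC)COCc1ccccc1 | intermediate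
10 | diethyl (2-hydroxyethyl)phosphonate | CCOP(=O)(CCO)OCC | starting material
11 | diethyl [2-(tert-butyldimethylsilyloxy)ethyl]phosphonate | CCOP(=O)(CCO[Si](C)(C)C(C)(C)C)OCC | intermediate
12 | diethyl [2-(tert-butyldimethylsilyloxy)-1-lithioethyl]phosphonate | [Li]C(CO[Si](C)(C)C(C)(C)C)P(=O)(OCC)OCC | intermediate (not isolated)
13 | diethyl [(4R)-5-(benzyloxy)-1-(tert-butyldimethylsilyloxy)-4-{[2-methoxy-6-methyl-4-(triisopropylsilyloxy)benzoyl]oxy}-4-methyl-3-oxopentan-2-yl]phosphonate (both epimers at C2 of the chain) | CCOP(=O)(OCC)C(CO[Si](C)(C)C(C)(C)C)C(=O)[C@](C)(OC(=O)c1c(C)cc(O[Si](C(C)C)(C(C)C)C(C)C)cc1OC)COCc1ccccc1 | intermediate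
14 | diethyl [(4R)-1-(tert-butyldimethylsilyloxy)-5-hydroxy-4-{[2-methoxy-6-methyl-4-(triisopropylsilyloxy)benzoyl]oxy}-4-methyl-3-oxopentan-2-yl]phosphonate | CCOP(=O)(OCC)C(CO[Si](C)(C)C(C)(C)C)C(=O)[C@](C)(OC(=O)c1c(C)cc(O[Si](C(C)C)(C(C)C)C(C)C)cc1OC)CO | intermediate
15 | diethyl [(4R)-1-(tert-butyldimethylsilyloxy)-4-{[2-methoxy-6-methyl-4-(triisopropylsilyloxy)benzoyl]oxy}-4-methyl-3,5-dioxopentan-2-yl]phosphonate | CCOP(=O)(OCC)C(CO[Si](C)(C)C(C)(C)C)C(=O)[C@](C)(OC(=O)c1c(C)cc(O[Si](C(C)C)(C(C)C)C(C)C)cc1OC)C=O | intermediate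
16 | but-3-yn-2-ol (racemic) | CC(O)C#C | starting material
17 | (E)-1-bromoprop-1-ene | C/C=C/Br | starting material
18 | (5E)-hept-5-en-3-yn-2-ol (racemic) | C/C=C/C#CC(C)O | intermediate
19 | (5E)-hept-5-en-3-yn-2-one | C/C=C/C#CC(C)=O | intermediate
20 | (5E)-2-(trimethylsilyloxy)hepta-1,5-dien-3-yne | C/C=C/C#CC(=C)O[Si](C)(C)C | intermediate
21 | diethyl [(4R,5R,10E)-1-(tert-butyldimethylsilyloxy)-5-(difluoroboranyloxy)-4-{[2-methoxy-6-methyl-4-(triisopropylsilyloxy)benzoyl]oxy}-4-methyl-3,7-dioxododec-10-en-8-yn-2-yl]phosphonate | C/C=C/C#CC(=O)C[C@@H](OB(F)F)[C@@](C)(OC(=O)c1c(C)cc(O[Si](C(C)C)(C(C)C)C(C)C)cc1OC)C(=O)C(CO[Si](C)(C)C(C)(C)C)P(=O)(OCC)OCC | intermediate (not isolated)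
22 | (1R,6R)-3-[(tert-butyldimethylsilyloxy)methyl]-6-hydroxy-1-methyl-2-oxo-4-[(3E)-pent-3-en-1-yn-1-yl]cyclohex-3-en-1-yl 2-methoxy-6-methyl-4-(triisopropylsilyloxy)benzoate | C/C=C/C#CC1=C(CO[Si](C)(C)C(C)(C)C)C(=O)[C@](C)(OC(=O)c2c(C)cc(O[Si](C(C)C)(C(C)C)C(C)C)cc2OC)[C@H](O)C1 | intermediate
23 | (1R,6R)-6-hydroxy-3-(hydroxymethyl)-1-methyl-2-oxo-4-[(3E)-pent-3-en-1-yn-1-yl]cyclohex-3-en-1-yl 4-hydroxy-2-methoxy-6-methylbenzoate | C/C=C/C#CC1=C(CO)C(=O)[C@](C)(OC(=O)c2c(C)cc(O)cc2OC)[C@H](O)C1 | intermediate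
24 | (6R,7R)-6-hydroxy-7-methyl-8-oxo-3-[(1E)-prop-1-en-1-yl]-5,6,7,8-tetrahydro-1H-isochromen-7-yl 4-hydroxy-2-methoxy-6-methylbenzoate | C/C=C/C1=CC2=C(CO1)C(=O)[C@](C)(OC(=O)c1c(C)cc(O)cc1OC)[C@H](O)C2 | target

**Step count and risks**

Total step count: 16. Longest linear sequence: 11 steps (steps 1–4, 6, 8–10, 14–16, from orsellinic acid).

Steps most likely to fail:

1. Step 14. The aldol addition may show poor facial selectivity at the congested aldehyde, or the base-induced ring closure to the tetrasubstituted enone may be outrun by beta-elimination or retro-aldol cleavage of the boron-bound aldol. Fallback, setting out from 15 and 19 and coming back at 23: the two bonds are made in separate, isolated stages through a closed boron aldol.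
   - 19 is enolised with chlorodicyclohexylborane and Et3N (Et2O, −78 to 0 °C) to the boron enolate F1, which is added to 15 at −78 °C to give the boron aldolate F2.
   - Work-up with methanol and pH 7 buffer releases the aldol F3, and Et3SiOTf/2,6-lutidine caps the carbinol as the triethylsilyl ether F4; C6 epimers can be separated at this stage.
   - NaH in THF (0 °C to rt) closes the ring by Horner–Wadsworth–Emmons reaction to the silyl-protected enynone F5.
   - The conditions of step 15 remove the triethylsilyl group together with the other two silyl groups and give 23.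

2. Step 6. Acyl transfer to the tertiary alcohol may be too slow, so that trifluoroacetylation of 7 or loss of the aryl silyl ether in the acidic medium takes over. Fallback, setting out from 1 and 7 and coming back at 9: the aroyl group is delivered as a ketene.
   - 1 is condensed with acetone ((CF3CO)2O, CF3CO2H) to the benzodioxinone F6 and silylated (i-Pr3SiCl, imidazole) to F7.
   - Heating F7 with 7 in toluene (or irradiation near 300 nm) expels acetone, and the quinoketene F8 is trapped by the tertiary hydroxyl to give the salicylate ester F9.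
   - O-Methylation (MeI, K2CO3, acetone) gives 9.

3. Step 8. Acylation of the lithiated phosphonate by the congested methyl ester may be sluggish, leaving the carbanion time to lose silyloxide by beta-elimination. Fallback, setting out from 9 and coming back at 13: acyl substitution is replaced by carbonyl addition and oxidation.
   - DIBAL-H (CH2Cl2, −78 °C) reduces the methyl ester of 9 to the aldehyde F10.
   - The lithiated phosphonate 12 adds to F10 within minutes at −78 °C to give the beta-hydroxy phosphonate F11.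
   - Dess–Martin oxidation of F11 gives 13.

Further compounds
F1 | step 14 | (5E)-2-(dicyclohexylboranyloxy)hepta-1,5-dien-3-yne | C/C=C/C#CC(=C)OB(C1CCCCC1)C1CCCCC1
F2 | step 14 | diethyl [(4R,5R,10E)-1-(tert-butyldimethylsilyloxy)-5-(dicyclohexylboranyloxy)-4-{[2-methoxy-6-methyl-4-(triisopropylsilyloxy)benzoyl]oxy}-4-methyl-3,7-dioxododec-10-en-8-yn-2-yl]phosphonate | C/C=C/C#CC(=O)C[C@@H](OB(C1CCCCC1)C1CCCCC1)[C@@](C)(OC(=O)c1c(C)cc(O[Si](C(C)C)(C(C)C)C(C)C)cc1OC)C(=O)C(CO[Si](C)(C)C(C)(C)C)P(=O)(OCC)OCC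
F3 | step 14 | diethyl [(4R,5R,10E)-1-(tert-butyldimethylsilyloxy)-5-hydroxy-4-{[2-methoxy-6-methyl-4-(triisopropylsilyloxy)benzoyl]oxy}-4-methyl-3,7-dioxododec-10-en-8-yn-2-yl]phosphonate | C/C=C/C#CC(=O)C[C@@H](O)[C@@](C)(OC(=O)c1c(C)cc(O[Si](C(C)C)(C(C)C)C(C)C)cc1OC)C(=O)C(CO[Si](C)(C)C(C)(C)C)P(=O)(OCC)OCC
F4 | step 14 | diethyl [(4R,5R,10E)-1-(tert-butyldimethylsilyloxy)-4-{[2-methoxy-6-methyl-4-(triisopropylsilyloxy)benzoyl]oxy}-4-methyl-3,7-dioxo-5-(triethylsilyloxy)dodec-10-en-8-yn-2-yl]phosphonate | C/C=C/C#CC(=O)C[C@@H](O[Si](CC)(CC)CC)[C@@](C)(OC(=O)c1c(C)cc(O[Si](C(C)C)(C(C)C)C(C)C)cc1OC)C(=O)C(CO[Si](C)(C)C(C)(C)C)P(=O)(OCC)OCC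
F5 | step 14 | (1R,6R)-3-[(tert-butyldimethylsilyloxy)methyl]-1-methyl-2-oxo-4-[(3E)-pent-3-en-1-yn-1-yl]-6-(triethylsilyloxy)cyclohex-3-en-1-yl 2-methoxy-6-methyl-4-(triisopropylsilyloxy)benzoate | C/C=C/C#CC1=C(CO[Si](C)(C)C(C)(C)C)C(=O)[C@](C)(OC(=O)c2c(C)cc(O[Si](C(C)C)(C(C)C)C(C)C)cc2OC)[C@H](O[Si](CC)(CC)CC)C1
F6 | step 6 | 7-hydroxy-2,2,5-trimethyl-4H-1,3-benzodioxin-4-one | Cc1cc(O)cc2OC(C)(C)OC(=O)c12
F7 | step 6 | 2,2,5-trimethyl-7-(triisopropylsilyloxy)-4H-1,3-benzodioxin-4-one | Cc1cc(O[Si](C(C)C)(C(C)C)C(C)C)cc2OC(C)(C)OC(=O)c12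
F8 | step 6 | 5-methyl-6-(oxomethylidene)-3-(triisopropylsilyloxy)cyclohexa-2,4-dien-1-one | CC1=CC(O[Si](C(C)C)(C(C)C)C(C)C)=CC(=O)C1=C=O
F9 | step 6 | methyl (2R)-3-(benzyloxy)-2-{[2-hydroxy-6-methyl-4-(triisopropylsilyloxy)benzoyl]oxy}-2-methylpropanoate | COC(=O)[C@](C)(OC(=O)c1c(C)cc(O[Si](C(C)C)(C(C)C)C(C)C)cc1O)COCc1ccccc1
F10 | step 8 | (2R)-1-(benzyloxy)-2-methyl-3-oxopropan-2-yl 2-methoxy-6-methyl-4-(triisopropylsilyloxy)benzoate | O=C[C@](C)(OC(=O)c1c(C)cc(O[Si](C(C)C)(C(C)C)C(C)C)cc1OC)COCc1ccccc1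
F11 | step 8 | diethyl [(4R)-5-(benzyloxy)-1-(tert-butyldimethylsilyloxy)-3-hydroxy-4-{[2-methoxy-6-methyl-4-(triisopropylsilyloxy)benzoyl]oxy}-4-methylpentan-2-yl]phosphonate (mixture at C2 and C3) | CCOP(=O)(OCC)C(CO[Si](C)(C)C(C)(C)C)C(O)[C@](C)(OC(=O)c1c(C)cc(O[Si](C(C)C)(C(C)C)C(C)C)cc1OC)COCc1ccccc1
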